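**Retrosynthetic overview**
- The C2–aryl bond is made last. The flavanone is cut to a 7‑hydroxychromone and an arylboronic acid. A Rh/chiral‑diene 1,4‑arylation breaks the aromaticity of the γ‑pyrone ring, joins both halves and sets C2 (S), with all three OH groups free.
- The C ring is the only ring built. It is closed as the pyrone from an o‑MOM‑oxyacetophenone through its enaminone, and both MOM groups are lost in the same pot.
- The side chain comes from the 3‑prenyl group. Shi epoxidation sets (R), and Ti(III) radical isomerisation gives the isopropenyl carbinol.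
- All three prenyl groups come from aqueous C‑prenylation of two cheap phenols, 2,4‑dihydroxyacetophenone and 4‑iodophenol.
- Ring order: rings A and B are bought, ring C is formed aromatic in step 5 and dearomatised in step 8.

Assumption: the Rh/(S,S)‑Ph‑bod* catalyst selects the chromone face in the same sense as it does for 2‑cyclohexenone. Both ligand antipodes are commercial, so the sense can be switched if needed.

**Step 1**
Reactants: 1 2,4‑dihydroxyacetophenone; 2 prenyl bromide (1‑bromo‑3‑methylbut‑2‑ene)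
Product: 3 1‑[2,4‑dihydroxy‑3‑(3‑methylbut‑2‑enyl)phenyl]ethanone
Conditions: KOH (2 equiv), H2O, 2 (1.0 equiv), 0 °C → rt; chromatography
Reagents that add atoms: none
Why: Kornblum‑type C‑alkylation of an ambident resorcinolate, in which water hydrogen‑bonds the phenoxide oxygens so that the allylic bromide is taken by the doubly activated C3 between them (via the cyclohexadienone, which re‑aromatises), a known nuclear prenylation of moderate yield (about 30–40 %) whose 5‑C‑ and O‑prenyl isomers are separable.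

**Step 2**
Reactants: 3 1‑[2,4‑dihydroxy‑3‑(3‑methylbut‑2‑enyl)phenyl]ethanone
Product: 4 1‑[2,4‑bis(methoxymethoxy)‑3‑(3‑methylbut‑2‑enyl)phenyl]ethanone
Conditions: NaH (2.5 equiv), MOMCl (2.6 equiv), DMF, 0 °C → rt
Reagents that add atoms: chloromethyl methyl ether (MOMCl), COCCl
Why: Williamson‑type O‑alkylation of both phenoxides (the chelated 2‑OH needs NaH) masks the two ortho oxygens that would otherwise open the epoxide made next, and both groups fall off inside the later ring closure, so protection costs only this one operation.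

**Step 3**
Reactants: 4 1‑[2,4‑bis(methoxymethoxy)‑3‑(3‑methylbut‑2‑enyl)phenyl]ethanone
Product: 5 1‑[3‑{[(2R)‑3,3‑dimethyloxiran‑2‑yl]methyl}‑2,4‑bis(methoxymethoxy)phenyl]ethanone
Conditions: D‑fructose‑derived Shi ketone (30 mol %), Oxone, K2CO3, Bu4NHSO4 (cat.), MeCN–DMM / aq Na2B4O7–EDTA (pH 10.5), 0 °C
Reagents that add atoms: potassium peroxymonosulfate (active part of Oxone), [K+].[O-]S(=O)(=O)OO
Why: Shi asymmetric epoxidation, in which the chiral dioxirane attacks the only alkene through the spiro transition state that gives (R)‑epoxides from RCH2CH=CMe2 olefins (typically 90–95 % ee) and so sets the side‑chain stereocentre, while the aryl ketone and MOM acetals are inert at pH 10.5 and 0 °C.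

**Step 4**
Reactants: 5 1‑[3‑{[(2R)‑3,3‑dimethyloxiran‑2‑yl]methyl}‑2,4‑bis(methoxymethoxy)phenyl]ethanone
Product: 6 1‑{3‑[(2R)‑2‑hydroxy‑3‑methylbut‑3‑enyl]‑2,4‑bis(methoxymethoxy)phenyl}ethanone
Conditions: Cp2TiCl2 (2.5 equiv), Mn dust (8 equiv), degassed dry THF, rt; brief cold 1 M HCl work‑up
Reagents that add atoms: none
Why: Nugent–RajanBabu titanocene(III) epoxide opening, in which C–O homolysis occurs only at the tertiary carbon and the tertiary radical gives up a methyl hydrogen to a second Cp2TiCl (mixed disproportionation) to leave the isopropenyl carbinol, so the secondary C–O bond is never broken and (R) is retained, and the radical pathway avoids the cationic capture by the ortho‑OMOM oxygens that Lewis acids would cause.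

**Step 5**
Reactants: 6 1‑{3‑[(2R)‑2‑hydroxy‑3‑methylbut‑3‑enyl]‑2,4‑bis(methoxymethoxy)phenyl}ethanone
Product: 8 7‑hydroxy‑8‑[(2R)‑2‑hydroxy‑3‑methylbut‑3‑enyl]‑4H‑chromen‑4‑one, via enaminone 7 (not isolated)
Conditions: DMF‑DMA (3 equiv), toluene, 90 °C; evaporate; HCl (3 equiv), MeOH, 40 °C; NaHCO3 work‑up; recrystallise (ee upgrade)
Reagents that add atoms: N,N‑dimethylformamide dimethyl acetal, COC(OC)N(C)C
Why: Enaminone chromone synthesis, in which the amide acetal condenses with the methyl ketone, methanolic HCl removes both MOM groups as dimethoxymethane and the freed 2‑OH adds to the β‑carbon and expels dimethylamine (addition–elimination) to close the γ‑pyrone, while the allylic carbinol, whose alkene is deactivated by the adjacent oxygen, tolerates dilute acid and its stereocentre takes no part.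

**Step 6**
Reactants: 9 4‑iodophenol; 2 prenyl bromide
Product: 10 4‑iodo‑2,6‑bis(3‑methylbut‑2‑enyl)phenol
Conditions: KOH (2.2 equiv), H2O, 2 (2.2 equiv), rt; chromatography
Reagents that add atoms: none
Why: o,o'‑Diprenylation of a para‑blocked phenoxide in water (Kornblum C‑alkylation), a known reaction of p‑halophenols in which hydrogen bonding suppresses O‑alkylation and iodine blocks the para position, so two successive ortho attacks give the symmetric phenol.

**Step 7**
Reactants: 10 4‑iodo‑2,6‑bis(3‑methylbut‑2‑enyl)phenol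
Product: 12 [4‑hydroxy‑3,5‑bis(3‑methylbut‑2‑enyl)phenyl]boronic acid, via dilithiated phenolate 11 (not isolated)
Conditions: B(OiPr)3 (1.5 equiv), THF, −78 °C, n‑BuLi (2.2 equiv) added slowly; → 0 °C; 1 M HCl to pH 5
Reagents that add atoms: triisopropyl borate, CC(C)OB(OC(C)C)OC(C)C; water, O
Why: Iodine–lithium exchange on the lithium phenoxide with in‑situ borate quench, which works because exchange on an aryl iodide is faster than attack of n‑BuLi on the borate, the aryllithium is trapped at once, mild hydrolysis frees the boronic acid, and the prenyl groups are inert at −78 °C.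

**Step 8** (key step)
Reactants: 8 7‑hydroxy‑8‑[(2R)‑2‑hydroxy‑3‑methylbut‑3‑enyl]‑4H‑chromen‑4‑one; 12 [4‑hydroxy‑3,5‑bis(3‑methylbut‑2‑enyl)phenyl]boronic acid
Product: 13 (2S)‑7‑hydroxy‑8‑[(2R)‑2‑hydroxy‑3‑methylbut‑3‑enyl]‑2‑[4‑hydroxy‑3,5‑bis(3‑methylbut‑2‑enyl)phenyl]‑2,3‑dihydro‑4H‑chromen‑4‑one (target)
Conditions: [RhCl(C2H4)2]2 (2.5 mol %), (S,S)‑Ph‑bod* (5.5 mol %), aq KOH (5 mol %, 1 equiv per Rh, pre‑mixed), 12 (2.5 equiv in two portions), dioxane/H2O 10:1, 30–40 °C
Reagents that add atoms: none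
Why: Hayashi–Miyaura asymmetric 1,4‑addition used as a dearomative arylation, in which aryl–Rh(I) inserts the C2=C3 bond of the γ‑pyrone on the face left open by the C2‑symmetric diene (the ligand sense that gives (S)‑3‑arylcyclohexanone maps without a CIP change onto 2S) and water protonates the rhodium enolate faster than aryloxide elimination, the isolated tri‑ and 1,1‑disubstituted alkenes do not insert, no free base is present to racemise the 4'‑hydroxyflavanone, and the reaction, known at 97 % ee or better on protected chromones, is stretched here to three free OH groups at the cost of excess 12.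

**Compound list**
1 | 2,4‑dihydroxyacetophenone | CC(=O)c1ccc(O)cc1O | starting material
2 | prenyl bromide | CC(C)=CCBr | starting material
3 | 1‑[2,4‑dihydroxy‑3‑(3‑methylbut‑2‑enyl)phenyl]ethanone | CC(=O)c1ccc(O)c(CC=C(C)C)c1O | intermediate
4 | 1‑[2,4‑bis(methoxymethoxy)‑3‑(3‑methylbut‑2‑enyl)phenyl]ethanone | CC(=O)c1ccc(OCOC)c(CC=C(C)C)c1OCOC | intermediate
5 | 1‑[3‑{[(2R)‑3,3‑dimethyloxiran‑2‑yl]methyl}‑2,4‑bis(methoxymethoxy)phenyl]ethanone | CC(=O)c1ccc(OCOC)c(C[C@H]2OC2(C)C)c1OCOC | intermediate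
6 | 1‑{3‑[(2R)‑2‑hydroxy‑3‑methylbut‑3‑enyl]‑2,4‑bis(methoxymethoxy)phenyl}ethanone | C=C(C)[C@H](O)Cc1c(OCOC)ccc(C(C)=O)c1OCOC | intermediate
7 | (E)‑3‑(dimethylamino)‑1‑{3‑[(2R)‑2‑hydroxy‑3‑methylbut‑3‑enyl]‑2,4‑bis(methoxymethoxy)phenyl}prop‑2‑en‑1‑one | C=C(C)[C@H](O)Cc1c(OCOC)ccc(C(=O)/C=C/N(C)C)c1OCOC | intermediate
8 | 7‑hydroxy‑8‑[(2R)‑2‑hydroxy‑3‑methylbut‑3‑enyl]‑4H‑chromen‑4‑one | C=C(C)[C@H](O)Cc1c(O)ccc2c1OC=CC2=O | intermediate
9 | 4‑iodophenol | Oc1ccc(I)cc1 | starting material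
10 | 4‑iodo‑2,6‑bis(3‑methylbut‑2‑enyl)phenol | CC(C)=CCc1cc(I)cc(CC=C(C)C)c1O | intermediate
11 | lithium 4‑lithio‑2,6‑bis(3‑methylbut‑2‑enyl)phenolate | [Li]Oc1c(CC=C(C)C)cc([Li])cc1CC=C(C)C | intermediate
12 | [4‑hydroxy‑3,5‑bis(3‑methylbut‑2‑enyl)phenyl]boronic acid | CC(C)=CCc1cc(B(O)O)cc(CC=C(C)C)c1O | intermediate
13 | (2S)‑7‑hydroxy‑8‑[(2R)‑2‑hydroxy‑3‑methylbut‑3‑enyl]‑2‑[4‑hydroxy‑3,5‑bis(3‑methylbut‑2‑enyl)phenyl]chroman‑4‑one | C=C(C)[C@H](O)Cc1c(O)ccc2c1O[C@H](c1cc(CC=C(C)C)c(O)c(CC=C(C)C)c1)CC2=O | target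

**Totals**
- Total step count: 8.
- Longest linear sequence: 6 (steps 1–5 and 8).

**Steps most likely to fail**

Step 8. The risks are protodemetalation of the aryl–Rh species by the acidic 7‑OH, sluggish insertion into the electron‑rich chromone, and loss of ee. The fallback sets out from 8 and 10 and comes back at 13, changing the end‑game from unprotected to silyl‑masked. Compound 8 is silylated on both hydroxyls (TBSOTf, 2,6‑lutidine, CH2Cl2, 0 °C) to the bis‑TBS chromone F1. Compound 10 is silylated in the same way to the iodoaryl TBS ether F2, which with n‑BuLi/B(OiPr)3 gives the O‑TBS boronic acid F3. The same Rh/(S,S)‑Ph‑bod* addition of F3 to F1, now with no acidic proton, gives the tris‑TBS flavanone F4. Et3N·3HF in MeCN is acidic, so no retro‑oxa‑Michael occurs, and it releases 13.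

Step 5. The risks are that the amide acetal reacts with the allylic alcohol, or that acid closes the 7‑OH onto the side‑chain alkene. The fallback sets out from 4 and comes back at 8, building the pyrone before the side chain is oxidised. Compound 4 with DMF‑DMA gives the prenyl enaminone F5, and methanolic HCl gives 7‑hydroxy‑8‑prenylchromone F6. TBSCl/imidazole then gives the 7‑O‑TBS prenylchromone F7. Shi epoxidation with the same D‑fructose ketone gives the (R)‑epoxide F8, and Cp2TiCl gives the O‑TBS allylic alcohol F9. TBAF buffered with AcOH returns 8.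

Step 4. The risks are deoxygenation back to the alkene, reductive opening, or ketone formation in place of the allylic alcohol. The fallback sets out from 4 and comes back at 6, replacing steps 3 and 4 and avoiding the epoxide altogether. A Schenck ene reaction of 4 (O2, tetraphenylporphyrin, hν, CH2Cl2) gives the racemic secondary allylic hydroperoxide F10. PPh3 reduces it to the racemic allylic alcohol F11, which is separated from the tertiary styrenyl regioisomer. Sharpless kinetic resolution (Ti(OiPr)4, L‑(+)‑DIPT, TBHP 0.6 equiv, −20 °C) consumes the (S)‑alcohol as the epoxy alcohol F12. It leaves the (R)‑alcohol, which is 6, in at most 50 % yield.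

**Further compounds**
F1 | step 8 | 7‑(tert‑butyldimethylsilyloxy)‑8‑[(2R)‑2‑(tert‑butyldimethylsilyloxy)‑3‑methylbut‑3‑enyl]‑4H‑chromen‑4‑one | C=C(C)[C@H](O[Si](C)(C)C(C)(C)C)Cc1c(O[Si](C)(C)C(C)(C)C)ccc2c1OC=CC2=O
F2 | step 8 | tert‑butyl[4‑iodo‑2,6‑bis(3‑methylbut‑2‑enyl)phenoxy]dimethylsilane | CC(C)=CCc1cc(I)cc(CC=C(C)C)c1O[Si](C)(C)C(C)(C)C
F3 | step 8 | [4‑(tert‑butyldimethylsilyloxy)‑3,5‑bis(3‑methylbut‑2‑enyl)phenyl]boronic acid | CC(C)=CCc1cc(B(O)O)cc(CC=C(C)C)c1O[Si](C)(C)C(C)(C)C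
F4 | step 8 | (2S,2''R)‑tris‑O‑TBS ether of 13 | C=C(C)[C@H](O[Si](C)(C)C(C)(C)C)Cc1c(O[Si](C)(C)C(C)(C)C)ccc2c1O[C@H](c1cc(CC=C(C)C)c(O[Si](C)(C)C(C)(C)C)c(CC=C(C)C)c1)CC2=O
F5 | step 5 | (E)‑1‑[2,4‑bis(methoxymethoxy)‑3‑(3‑methylbut‑2‑enyl)phenyl]‑3‑(dimethylamino)prop‑2‑en‑1‑one | CC(C)=CCc1c(OCOC)ccc(C(=O)/C=C/N(C)C)c1OCOC
F6 | step 5 | 7‑hydroxy‑8‑(3‑methylbut‑2‑enyl)‑4H‑chromen‑4‑one | CC(C)=CCc1c(O)ccc2c1OC=CC2=O
F7 | step 5 | 7‑(tert‑butyldimethylsilyloxy)‑8‑(3‑methylbut‑2‑enyl)‑4H‑chromen‑4‑one | CC(C)=CCc1c(O[Si](C)(C)C(C)(C)C)ccc2c1OC=CC2=O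
F8 | step 5 | 7‑(tert‑butyldimethylsilyloxy)‑8‑{[(2R)‑3,3‑dimethyloxiran‑2‑yl]methyl}‑4H‑chromen‑4‑one | CC1(C)O[C@@H]1Cc1c(O[Si](C)(C)C(C)(C)C)ccc2c1OC=CC2=O
F9 | step 5 | 7‑(tert‑butyldimethylsilyloxy)‑8‑[(2R)‑2‑hydroxy‑3‑methylbut‑3‑enyl]‑4H‑chromen‑4‑one | C=C(C)[C@H](O)Cc1c(O[Si](C)(C)C(C)(C)C)ccc2c1OC=CC2=O
F10 | step 4 | rac‑1‑{3‑(2‑hydroperoxy‑3‑methylbut‑3‑enyl)‑2,4‑bis(methoxymethoxy)phenyl}ethanone | C=C(C)C(OO)Cc1c(OCOC)ccc(C(C)=O)c1OCOC
F11 | step 4 | rac‑1‑{3‑(2‑hydroxy‑3‑methylbut‑3‑enyl)‑2,4‑bis(methoxymethoxy)phenyl}ethanone | C=C(C)C(O)Cc1c(OCOC)ccc(C(C)=O)c1OCOC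
F12 | step 4 | 1‑{3‑[(2S)‑2‑hydroxy‑2‑[(2R)‑2‑methyloxiran‑2‑yl]ethyl]‑2,4‑bis(methoxymethoxy)phenyl}ethanone | C[C@@]1(CO1)[C@@H](O)Cc1c(OCOC)ccc(C(C)=O)c1OCOC
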